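The polyene is cut at the C10–C11 single bond. This is the sp2–sp2 link between the trisubstituted C9=C10 alkene beside ring A (cyclohex-1-ene, palmitate at C3) and the C11=C12 alkene leading to ring B (cyclohex-2-ene, myristate at C3', stereocentre C6'). One stereoretentive Suzuki–Miyaura coupling of a ring A trienylboronate with a ring B heptaenyl iodide completes the chromophore. Both esters are already in place, so the two hydroxyls never have to be told apart. Both rings come from one racemic trans-3-hydroxy-α-ionone: its (3R,6R) enantiomer becomes ring B, and its (3S,6S) enantiomer becomes ring A by base-induced alkene migration.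

Key step: step 10

Numbering: carotenoid numbering is used (ring A = C1–C6, chain C7–C15, primed numbers for the ring B half). In the ionones, C3 is the carbinol carbon and C6 the ring carbon that bears the side chain.

Assumption: toward 2 the lipase shows the spatial preference it shows toward 3-hydroxy-β-ionone-type rings (CH2–CMe2 flank in the large pocket), so the (3S,6S) alcohol is the one acylated; with the opposite preference, alcohol and acetate would only exchange roles at the cost of one mild methanolysis.

Step 1
Reactants: 1 (±)-α-ionone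
Product: 2 (±)-trans-3-hydroxy-α-ionone (equal amounts of the 3R,6R and 3S,6S forms)
Conditions: engineered cytochrome P450 monooxygenase (P450 BM3, CYP102A1 variant), NADP+ (cat.), glucose dehydrogenase, D-glucose, air, potassium phosphate buffer pH 7.5, 2% v/v EtOH, 25 °C
Reagents that add atoms: dioxygen, O=O
Why: Enzymatic allylic hydroxylation (hydrogen abstraction and oxygen rebound at the haem iron) is known for α-ionone to strike the C3 methylene and to deliver oxygen to the ring face opposite the C6 side chain in either enantiomer, which sets the 3,6-trans relation.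

Step 2
Reactants: 2 (±)-trans-3-hydroxy-α-ionone
Product: 3 (3R,6R)-3-hydroxy-α-ionone (alcohol left unreacted) and 4 (3S,6S)-3-acetoxy-α-ionone (ester formed)
Conditions: lipase PS (Burkholderia cepacia, immobilised), vinyl acetate, MTBE, 30 °C, stopped near half conversion; separation on silica gel
Reagents that add atoms: vinyl acetate, C=COC(C)=O
Why: Lipase-catalysed kinetic resolution by irreversible transesterification should acylate only the enantiomer that places the CH2–CMe2 flank of the carbinol in the large pocket, so the absolute configuration of both ring series is fixed here by sorting the two trans enantiomers.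

Step 3
Reactants: 3 (3R,6R)-3-hydroxy-α-ionone; 5 myristoyl chloride
Product: 6 (3R,6R)-3-myristoyloxy-α-ionone
Conditions: Et3N, DMAP (cat.), CH2Cl2, 0 °C to rt
Reagents that add atoms: none
Why: DMAP-catalysed O-acylation takes place at oxygen, so the C3–O bond and both stereocentres stay as they are, and the myristate that the target needs also shields the sensitive allylic alcohol in the following steps.

Step 4
Reactants: 6 (3R,6R)-3-myristoyloxy-α-ionone
Product: 8 ring B (7'E,9'E)-dienyl pinacolboronate (Bpin on C10'; myristate at C3'), via lithium alkoxide adduct 7 (not isolated)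
Conditions: CH2(Bpin)2 (1.3 equiv), lithium 2,2,6,6-tetramethylpiperidide (LiTMP, 1.2 equiv), THF, 0 °C; then 6, −78 °C to rt; water quench
Reagents that add atoms: bis(pinacolato)borylmethane CH2(Bpin)2, CC1(C)OB(CB2OC(C)(C)C(C)(C)O2)OC1(C)C
Why: In this boron–Wittig olefination the stabilised carbanion LiCH(Bpin)2 adds 1,2 to the methyl ketone faster than to the hindered secondary ester, and syn elimination of boron and oxygen from 7 should leave the remaining Bpin trans to the larger alkenyl group, giving the 9'E alkene (the minor 9'Z isomer is removed on silica gel) without touching C3' or C6'.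

Step 5
Reactants: 9 (2E,4E,6E)-2,7-dimethylocta-2,4,6-trienedial
Product: 11 (1E,3E,5E,7E,9E)-1,10-diiodo-3,8-dimethyldeca-1,3,5,7,9-pentaene, via iodotetraenal 10 (not isolated)
Conditions: CHI3 (5 equiv), CrCl2 (16 equiv), THF–1,4-dioxane, 0 °C to rt, dark
Reagents that add atoms: iodoform CHI3, IC(I)I
Why: In this twofold Takai olefination the geminal dichromium species made from CHI3 and divalent chromium adds to each aldehyde, and elimination from the less crowded arrangement gives the E-iodoalkene at both α-methyl enal termini.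

Step 6
Reactants: 8 ring B dienyl pinacolboronate; 11 pentaenyl diiodide (threefold excess)
Product: 12 ring B all-E heptaenyl iodide (iodine on C11; myristate at C3')
Conditions: Pd(PPh3)4 (5 mol %), TlOEt (1.5 equiv), degassed THF–H2O, rt, dark, argon; 8 added slowly; excess 11 recovered
Reagents that add atoms: none
Why: Suzuki–Miyaura alkenyl–alkenyl coupling with retention at both partners forms C10'–C11', and the excess of the symmetrical diiodide together with slow addition of 8 holds the reaction at monocoupling.

Step 7
Reactants: 4 (3S,6S)-3-acetoxy-α-ionone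
Product: 14 (3R)-3-hydroxy-β-ionone, via (3S,6S)-3-hydroxy-α-ionone 13 (not isolated)
Conditions: KOH, MeOH, rt, then 50 °C
Reagents that add atoms: none
Why: Hydroxide first cleaves the acetate, then reversible deprotonation of the C6 hydrogen (γ to the enone and doubly allylic) and reprotonation at C4 move the ring alkene from C4=C5 to C5=C6 (α- to β-ionone isomerisation), which erases C6 and leaves C3 untouched, its descriptor changing from S to R only because C2 now outranks C4.

Step 8
Reactants: 14 (3R)-3-hydroxy-β-ionone; 15 palmitoyl chloride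
Product: 16 (3R)-3-palmitoyloxy-β-ionone
Conditions: Et3N, DMAP (cat.), CH2Cl2, 0 °C to rt
Reagents that add atoms: none
Why: DMAP-catalysed O-acylation of the secondary homoallylic alcohol proceeds at oxygen with retention at C3 and installs the palmitate of ring A before the two halves meet.

Step 9
Reactants: 16 (3R)-3-palmitoyloxy-β-ionone
Product: 18 ring A (7E,9E)-trienyl pinacolboronate (Bpin on C10; palmitate at C3), via lithium alkoxide adduct 17 (not isolated)
Conditions: CH2(Bpin)2 (1.3 equiv), LiTMP (1.2 equiv), THF, 0 °C; then 16, −78 °C to rt; water quench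
Reagents that add atoms: bis(pinacolato)borylmethane CH2(Bpin)2, CC1(C)OB(CB2OC(C)(C)C(C)(C)O2)OC1(C)C
Why: Boron–Wittig olefination as in step 4, in which 1,2-addition to the dienone carbonyl at low temperature outruns attack on the ester, and syn boron–oxygen elimination from 17 should place Bpin trans to the bulky dienyl group to give the 9E alkene, the minor isomer being removed on silica gel.

Step 10
Reactants: 12 ring B heptaenyl iodide; 18 ring A trienyl pinacolboronate
Product: 19 (all-E,3R,3'R,6'R)-lutein 3-O-palmitate 3'-O-myristate (target)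
Conditions: Pd(PPh3)4 (10 mol %), TlOEt (1.5 equiv), degassed THF–H2O, rt, dark, argon, trace BHT
Reagents that add atoms: none
Why: Zerovalent palladium inserts into the carbon–iodine bond at C11 of 12 with retention, TlOEt in wet THF turns the C10 boronate of 18 into a borate and strips iodide from palladium as insoluble TlI, and transmetalation followed by reductive elimination, both with retention, forges the C10–C11 σ bond between two sp2 carbons. The closest known reaction type is the thallium-accelerated Suzuki–Miyaura alkenyl–alkenyl coupling used for sensitive polyenes. No ring is closed and no stereocentre is formed; C3, C3' and C6' lie far from the reacting carbons, so the only stereochemical demand is transfer of the E geometry of C9=C10 and C11=C12, which the stereoretentive elementary steps secure. The step needs chemoselectivity for the alkenyl iodide over the allylic myristate at C3' of ring B, and this rests on the far faster oxidative addition of the iodide at room temperature and on the poor binding of palladium to the trisubstituted C4'=C5' alkene, flanked by the C5' methyl group and the substituted C6'. The short reaction time at room temperature with little more than one equivalent of base should spare both fatty esters, and since no free hydroxyl is present the acyl groups cannot wander between the rings. In one operation a triene and a heptaene become the full decaene chromophore of the mixed diester.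

Compound list
1 | (±)-α-ionone, (E)-4-(2,6,6-trimethylcyclohex-2-en-1-yl)but-3-en-2-one, racemic | CC(=O)/C=C/C1C(C)=CCCC1(C)C | starting material
2 | (±)-trans-3-hydroxy-α-ionone, racemate, one enantiomer drawn | CC(=O)/C=C/[C@H]1C(C)=C[C@H](O)CC1(C)C | intermediate
3 | (3R,6R)-3-hydroxy-α-ionone, (E)-4-[(1R,4R)-4-hydroxy-2,6,6-trimethylcyclohex-2-en-1-yl]but-3-en-2-one | CC(=O)/C=C/[C@H]1C(C)=C[C@H](O)CC1(C)C | intermediate
4 | (3S,6S)-3-acetoxy-α-ionone, (1S,4S)-3,5,5-trimethyl-4-[(E)-3-oxobut-1-enyl]cyclohex-2-en-1-yl acetate | CC(=O)/C=C/[C@@H]1C(C)=C[C@@H](OC(C)=O)CC1(C)C | intermediate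
5 | myristoyl chloride (tetradecanoyl chloride) | CCCCCCCCCCCCCC(=O)Cl | starting material
6 | (3R,6R)-3-myristoyloxy-α-ionone, (1R,4R)-3,5,5-trimethyl-4-[(E)-3-oxobut-1-enyl]cyclohex-2-en-1-yl tetradecanoate | CC(=O)/C=C/[C@H]1C(C)=C[C@H](OC(=O)CCCCCCCCCCCCC)CC1(C)C | intermediate
7 | lithium alkoxide adduct of 6 with LiCH(Bpin)2, both C9' epimers | [Li+].[O-]C(C)(/C=C/[C@H]1C(C)=C[C@H](OC(=O)CCCCCCCCCCCCC)CC1(C)C)C(B1OC(C)(C)C(C)(C)O1)B1OC(C)(C)C(C)(C)O1 | intermediate
8 | (1R,4R)-3,5,5-trimethyl-4-[(1E,3E)-3-methyl-4-(4,4,5,5-tetramethyl-1,3,2-dioxaborolan-2-yl)buta-1,3-dienyl]cyclohex-2-en-1-yl tetradecanoate | CC1(C)OB(/C=C(C)/C=C/[C@H]2C(C)=C[C@H](OC(=O)CCCCCCCCCCCCC)CC2(C)C)OC1(C)C | intermediate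
9 | (2E,4E,6E)-2,7-dimethylocta-2,4,6-trienedial | O=C/C(C)=C/C=C/C=C(C)/C=O | starting material
10 | (2E,4E,6E,8E)-9-iodo-2,7-dimethylnona-2,4,6,8-tetraenal | O=C/C(C)=C/C=C/C=C(C)/C=C/I | intermediate
11 | (1E,3E,5E,7E,9E)-1,10-diiodo-3,8-dimethyldeca-1,3,5,7,9-pentaene | I/C=C/C(C)=C/C=C/C=C(C)/C=C/I | intermediate
12 | (1R,4R)-4-[(1E,3E,5E,7E,9E,11E,13E)-14-iodo-3,7,12-trimethyltetradeca-1,3,5,7,9,11,13-heptaenyl]-3,5,5-trimethylcyclohex-2-en-1-yl tetradecanoate | I/C=C/C(C)=C/C=C/C=C(C)/C=C/C=C(C)/C=C/[C@H]1C(C)=C[C@H](OC(=O)CCCCCCCCCCCCC)CC1(C)C | intermediate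
13 | (3S,6S)-3-hydroxy-α-ionone | CC(=O)/C=C/[C@@H]1C(C)=C[C@@H](O)CC1(C)C | intermediate
14 | (3R)-3-hydroxy-β-ionone, (E)-4-[(4R)-4-hydroxy-2,6,6-trimethylcyclohex-1-en-1-yl]but-3-en-2-one | O[C@@H]1CC(C)=C(/C=C/C(C)=O)C(C)(C)C1 | intermediate
15 | palmitoyl chloride (hexadecanoyl chloride) | CCCCCCCCCCCCCCCC(=O)Cl | starting material
16 | (3R)-3-palmitoyloxy-β-ionone, (1R)-3,5,5-trimethyl-4-[(E)-3-oxobut-1-enyl]cyclohex-3-en-1-yl hexadecanoate | CCCCCCCCCCCCCCCC(=O)O[C@@H]1CC(C)=C(/C=C/C(C)=O)C(C)(C)C1 | intermediate
17 | lithium alkoxide adduct of 16 with LiCH(Bpin)2, both C9 epimers | CCCCCCCCCCCCCCCC(=O)O[C@@H]1CC(C)=C(/C=C/C(C)([O-])C(B2OC(C)(C)C(C)(C)O2)B2OC(C)(C)C(C)(C)O2)C(C)(C)C1.[Li+] | intermediate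
18 | (1R)-3,5,5-trimethyl-4-[(1E,3E)-3-methyl-4-(4,4,5,5-tetramethyl-1,3,2-dioxaborolan-2-yl)buta-1,3-dienyl]cyclohex-3-en-1-yl hexadecanoate | CCCCCCCCCCCCCCCC(=O)O[C@@H]1CC(C)=C(/C=C/C(C)=C/B2OC(C)(C)C(C)(C)O2)C(C)(C)C1 | intermediate
19 | (all-E,3R,3'R,6'R)-3-(hexadecanoyloxy)-β,ε-caroten-3'-yl tetradecanoate (lutein 3-O-palmitate 3'-O-myristate) | CCCCCCCCCCCCCCCC(=O)O[C@@H]1CC(C)=C(/C=C/C(C)=C/C=C/C(C)=C/C=C/C=C(C)/C=C/C=C(C)/C=C/[C@H]2C(C)=C[C@H](OC(=O)CCCCCCCCCCCCC)CC2(C)C)C(C)(C)C1 | target

Total step count: 10. Longest linear sequence: 6 steps (1, 2, 3, 4, 6, 10 or 1, 2, 7, 8, 9, 10).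

Steps most likely to fail

Step 10. Transmetalation of the β,β-disubstituted alkenylboronate may be slower than the decay of the heptaenyl iodide through E/Z scrambling, homocoupling and protodeboronation. Zerovalent palladium may also ionise the allylic myristate. The fallback is a base-free Stille coupling with inverted polarity; it sets out from 18 and 12 and comes back to the route at 19. Boronate 18 is converted with retention (NaOMe, then ICl, THF, −78 °C) into the ring A trienyl iodide F1. Iodide 12 is stannylated (Me3SnSnMe3, Pd(PPh3)4 cat., THF, rt) to the ring B heptaenyl trimethylstannane F2. The two are joined at C10–C11 with Pd2(dba)3 and AsPh3 in NMP at rt. The hindered carbon is then the electrophile, the unhindered terminal stannane transmetalates quickly, and no base is present.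

Step 4. Three processes may compete with addition: enolisation of the methyl ketone, deprotonation at C6' followed by loss of the myristate, and weak discrimination between the methyl and alkenyl groups in the elimination, which would erode the 9' geometry. The fallback is the classical phosphonium salt chain extension; it sets out from 6 and comes back at 12, bypassing 8, 11 and step 6. VinylMgBr (THF, −78 °C) adds to the ketone of 6 to give the tertiary allylic alcohol F3. PPh3·HBr (CH2Cl2, 0 °C to rt) converts it by allylic transposition into the C15 phosphonium bromide F4. Wittig reaction with an excess of dialdehyde 9 (1,2-epoxybutane, reflux) gives the C25 apo-12-carotenal myristate F5, which is equilibrated to the all-E form by heating and then crystallised. Takai olefination (CHI3, CrCl2, THF, 0 °C) then gives 12.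

Step 9. The geometric selectivity at C9=C10 may be poor, and vinylogous deprotonation at C4 may be followed by loss of the palmitate. The fallback builds the trisubstituted alkene by stereospecific syn carbometalation of an alkyne; it sets out from 14 and comes back at 18. TBSCl and imidazole give the silyl ether F6. LDA, ClP(O)(OEt)2 and then more LDA (THF, −78 °C to rt) turn the methyl ketone into the terminal dienyne F7. Negishi carboalumination (Me3Al, Cp2ZrCl2 cat., CH2Cl2) followed by a quench of the alkenylalane with MeOBpin gives the silylated trienylboronate F8. HF·pyridine (THF, 0 °C) frees the hydroxy trienylboronate F9, and acylation with 15 (Et3N, DMAP) gives 18.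

Further compounds
F1 | step 10 | ring A trienyl iodide, (1R)-4-[(1E,3E)-4-iodo-3-methylbuta-1,3-dienyl]-3,5,5-trimethylcyclohex-3-en-1-yl hexadecanoate | CCCCCCCCCCCCCCCC(=O)O[C@@H]1CC(C)=C(/C=C/C(C)=C/I)C(C)(C)C1
F2 | step 10 | ring B heptaenyl trimethylstannane (Me3Sn on C11, all-E, 3'R,6'R) | C[Sn](C)(C)/C=C/C(C)=C/C=C/C=C(C)/C=C/C=C(C)/C=C/[C@H]1C(C)=C[C@H](OC(=O)CCCCCCCCCCCCC)CC1(C)C
F3 | step 4 | tertiary allylic alcohol from 6 and vinylMgBr, both C9' epimers | C=CC(C)(O)/C=C/[C@H]1C(C)=C[C@H](OC(=O)CCCCCCCCCCCCC)CC1(C)C
F4 | step 4 | C15 phosphonium bromide, [(2E,4E)-3-methyl-5-[(1R,4R)-4-tetradecanoyloxy-2,6,6-trimethylcyclohex-2-enyl]penta-2,4-dienyl]triphenylphosphonium bromide | c1ccccc1[P+](c1ccccc1)(c1ccccc1)C/C=C(C)/C=C/[C@H]1C(C)=C[C@H](OC(=O)CCCCCCCCCCCCC)CC1(C)C.[Br-]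
F5 | step 4 | C25 apo-12-carotenal myristate (all-E, 3'R,6'R) | O=C/C(C)=C/C=C/C=C(C)/C=C/C=C(C)/C=C/[C@H]1C(C)=C[C@H](OC(=O)CCCCCCCCCCCCC)CC1(C)C
F6 | step 9 | (3R)-3-(tert-butyldimethylsilyloxy)-β-ionone | CC(C)(C)[Si](C)(C)O[C@@H]1CC(C)=C(/C=C/C(C)=O)C(C)(C)C1
F7 | step 9 | (3R)-silyloxy dienyne, ring A–CH=CH–C≡CH | CC(C)(C)[Si](C)(C)O[C@@H]1CC(C)=C(/C=C/C#C)C(C)(C)C1
F8 | step 9 | (3R)-silyloxy (7E,9E)-trienyl pinacolboronate | CC(C)(C)[Si](C)(C)O[C@@H]1CC(C)=C(/C=C/C(C)=C/B2OC(C)(C)C(C)(C)O2)C(C)(C)C1
F9 | step 9 | (3R)-hydroxy (7E,9E)-trienyl pinacolboronate | O[C@@H]1CC(C)=C(/C=C/C(C)=C/B2OC(C)(C)C(C)(C)O2)C(C)(C)C1
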